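The runs come from a simulation with constants of no real substance; the scatter is artificial.

A stirred vessel at constant volume receives its Z or its E over 15 min, and the question is what that feed does to the D present at the end.

| setting | maple | birch | grey | blue | red |
|---|---|---|---|---|---|
| Z | 0.40 M | 0.20 M | 0.40 M (fed, over 15 min) | 0.40 M | 0.40 M |
| E | 0.80 equiv | 0.80 equiv | 0.800 equiv | 0.800 equiv | 0.800 equiv (fed, over 15 min) |
| X | 15 mol% | 15 mol% | 15 mol% | 15 mol% | 15 mol% |
| remark | run made earlier | run made earlier | all else is in the flask from the start; the feed brings no volume worth counting | everything together at the start | all else is in the flask from the start; the feed brings no volume worth counting |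
| time |  |  | 80 min | 80 min | 80 min |

- maple (time / min: D / %, G / %): 6.00: 7.6, 12.8; 12.0: 13.9, 12.8; 25.0: 23.9, 11.2; 40.0: 30.2, 5.9; 80.0: 36.4, 2.6
- birch (time / min: D / %, G / %): 1.33: 0, 4.1; 2.50: 0, 3.6; 5.00: 1.2, 4.8; 8.00: 2.2, 6.7; 15.0: 6.5, 8.4

(each reading ± 1 percentage point)

- percentages count the Z that a species holds: one D counts as two
- the numbers in the tables scatter by 1 percentage point (one standard deviation)

* which flask leads in amount of D, in percent of the Z charged ("all alike" within 1.5 percentage points) (grey / blue / red / all alike)
* how much D is there at the end, in percent of the Z charged: grey
* how much D is there at the end, in percent of the Z charged: blue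
* how much D is there at the end, in percent of the Z charged: red

Each D holds two Z, which reads as a G that has taken up a further Z. So G plus D taken at 0.5, called here the made count, tells how much G has formed so far.

The bench rule says a steady feed costs about half its length, here 7.50 min. Maple has blue's recipe, and late in maple D climbs so slowly that this delay is worth 1.2 percentage points, so the rule leaves the fed flasks close to blue.

The rule assumes a feed that is short beside the span of the making. Maple's made count reads 16.6% at 6.00 min and 20.8% at 80.0 min. The window, meaning the time the final count would take at the average pace up to the first reading, is 7.52 min. The feed is twice that long, so the rule is past its border.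

By the end of the window a feed has delivered 50.1% of its charge. Taking G to need both Z and E, either feed should cut the made count to about that share, and D with it. This reckoning gives 18.2% in grey and in red, against maple's 36.4% for blue, so blue leads.

The forecast gave 36% for grey, 36.5% for blue, 36% for red and all alike, holding that “D is therefore not very sensitive to how G is delivered”. The flasks end with 22.2% in grey, 36.8% in blue and 22.3% in red, so blue leads.

    Z + G → D (k = 0.00350 M⁻¹ s⁻¹)
    2 X → J (k = 0.0610 M⁻¹ s⁻¹)
    Z + E + X → X + G (k = 0.0820 M⁻² s⁻¹)
    Z + E → Q (k = 0.00280 M⁻¹ s⁻¹)

Grey ends with 60.3% of blue's D, where the window over the feed gave 50.1%. A neighbouring flask is blue with Z at 0.10 M, a quarter of blue's charge. If the window stretches as the charge falls, it lasts 30.1 min. If the early pace falls with the square of the charge, that window yields a made count of 5.20%. The neighbouring flask ends with G at 3.12% and D at 7.28%, a made count of 6.76%.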